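**Plan**
- Retrosynthesis: remove the two O–SO3H groups and the aryl CHO (ortho-lithiation/formylation), then cut the C9=C11 alkene into an aryllithium plus a C11 aldehyde (addition, dehydration).
- The decalin is cut further at C9–C11 (carbonylation of an enol triflate), the second C4 methyl (cuprate), the C2–C3 bond of ring A (intramolecular alkene acylation) and the C10–C1 and C10–CH3 bonds (enolate alkylations), which leads back to (R)-carvone.
- Forward: ring B is the carvone ring. C10 is made quaternary, the enone is turned into the C9 ester, ring A is closed by attack of C3 on an acylium ion at C2, C4 is methylated, C2 is deoxygenated, C8 is set, and the arene is attached last.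
- Enabling feature: the carvone isopropenyl group on C5 (C4=C3H2) sits trans on ring B to the acetic acid arm on C10 (C1–C2). Its terminal carbon C3 closes a six-membered ring onto C2 and leaves a tertiary cation at C4, the later site of the gem-dimethyl group.
- Stereochemistry: C5 comes from (R)-carvone; C10 from alkylation anti to the isopropenyl group; C8 from hydrogenation on the α face, opposite the axial C10 methyl; the E alkene from elimination with the aryl group turned away from quaternary C10.

Key step: step 6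

Remark: the aryl sulfates of 32 and 33 are written as free hydrogen sulfates, as in the target structure; in practice they would be handled as sodium salts and set free as the acid on an acidic ion-exchange resin only at the end.
Numbering: drimane numbering is used for the decalin (C1–C10, C11 for the benzylic carbon), primed numbers for the arene; α is the face opposite the C10 methyl group.

**Step 1**
Reactants: 1 (R)-(−)-carvone
Product: 3 (5R)-2,6-dimethyl-5-(prop-1-en-2-yl)cyclohex-2-en-1-one (6-methylcarvone; C6 epimer mixture; trans epimer drawn), via lithium dienolate 2 (not isolated)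
Conditions: LiN(i-Pr)2, THF, −78 °C; MeI, −78 → 0 °C
Reagents that add atoms: iodomethane, CI
Why: Kinetic α′-deprotonation gives the cross-conjugated dienolate, which is C-methylated (enolate alkylation); the new centre (future C10) arises as an epimer mixture, which does not matter because it is made trigonal again in step 2.

**Step 2**
Reactants: 3 (5R)-6-methylcarvone
Product: 5 methyl 2-[(1S,6S)-1,3-dimethyl-2-oxo-6-(prop-1-en-2-yl)cyclohex-3-en-1-yl]acetate, via lithium dienolate 4 (not isolated)
Conditions: LiN(i-Pr)2, THF, −78 → 0 °C; BrCH2CO2Me, DMPU, −78 → −20 °C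
Reagents that add atoms: methyl bromoacetate, COC(=O)CBr
Why: Alkylation of the fully substituted α′-enolate (enolate alkylation) should occur anti to the neighbouring isopropenyl group, which sits pseudo-axial to avoid allylic strain with the enolate methyl, so the acetate arm (future C1–C2) ends up trans to the isopropenyl group and quaternary C10 is set.

**Step 3**
Reactants: 5 keto ester
Product: 7 methyl 2-[(1S,6S)-1,3-dimethyl-6-(prop-1-en-2-yl)-2-(trifluoromethanesulfonyloxy)cyclohex-2-en-1-yl]acetate, via lithium enolate 6 (not isolated)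
Conditions: LiBH(s-Bu)3, THF, −78 °C; PhNTf2, −78 °C → rt
Reagents that add atoms: N-phenylbis(trifluoromethanesulfonimide), O=S(=O)(N(c1ccccc1)S(=O)(=O)C(F)(F)F)C(F)(F)F
Why: Conjugate hydride reduction of the β-unsubstituted enone by the bulky borohydride, then O-triflation of the regiodefined enolate (reductive enol triflate formation); C8 stays trigonal, so no stereocentre is formed.

**Step 4**
Reactants: 7 enol triflate
Product: 8 methyl (5S,6S)-6-(2-methoxy-2-oxoethyl)-2,6-dimethyl-5-(prop-1-en-2-yl)cyclohex-1-ene-1-carboxylate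
Conditions: Pd(OAc)2 (cat.), dppp, CO (1 atm), MeOH, Et3N, DMF, 70 °C
Reagents that add atoms: carbon monoxide, [C-]#[O+]; methanol, CO
Why: Palladium-catalysed methoxycarbonylation of the enol triflate (oxidative addition to zerovalent palladium, CO insertion, methanolysis) attaches C11 to C9 as a hindered ester that should stay inert in steps 5 to 8; no stereocentre is formed.

**Step 5**
Reactants: 8 diester
Product: 9 2-[(1S,6S)-2-(methoxycarbonyl)-1,3-dimethyl-6-(prop-1-en-2-yl)cyclohex-2-en-1-yl]acetic acid
Conditions: LiOH, THF/MeOH/H2O, rt; then dilute HCl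
Reagents that add atoms: water, O
Why: Chemoselective saponification: hydroxide should attack only the unhindered acetate ester, because the tetrasubstituted conjugated ester on C9 is shielded by quaternary C10 and the C8 methyl group; no stereocentre is touched.

**Step 6**
Reactants: 9 acid
Product: 12 methyl (4aS,8aS)-2,5,8a-trimethyl-7-oxo-3,4,4a,7,8,8a-hexahydronaphthalene-1-carboxylate, via acid chloride 10 (not isolated), via β-chloro ketone 11 (not isolated)
Conditions: (COCl)2, DMF (cat.), CH2Cl2, 0 °C → rt, then concentrate; SnCl4, CH2Cl2, −78 → −20 °C; Et3N, rt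
Reagents that add atoms: none
Why: Oxalyl chloride turns acid 9 into acid chloride 10, which SnCl4 ionises to an acylium ion at C2; the terminal carbon C3 of the isopropenyl group on C5 attacks it, chloride captures the resulting tertiary C4 cation to give β-chloro ketone 11, and Et3N removes HCl by an E1cB path to give the conjugated enone 12. The closest known reaction type is the Lewis-acid-mediated intramolecular acylation of an alkene by an acid chloride (Darzens–Nenitzescu, Friedel–Crafts-type alkene acylation), long used to cyclise terpenoid olefinic acid chlorides to β-chloro cyclohexanones. Ring A is closed as a six-membered ring in a 6-endo-trig mode at the alkene (a type 2 cyclisation, the tether being attached to the internal alkene carbon C4), and the fusion should be trans because the two arms on C10 and C5 are already trans on ring B. No new stereocentre survives: the C4 chloride centre is transient and is erased on elimination, while C5 and C10 were set earlier and are not touched. The step needs chemoselectivity for the isopropenyl alkene over the C8=C9 alkene, which is deactivated by its ester and could only give a strained small ring. It also needs Markovnikov regioselectivity, secured by the tertiary cation at C4 and the six-membered transition state, and elimination toward C3 and not C5, secured by the acidity of the C3 protons next to the new ketone.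

**Step 7**
Reactants: 12 enone
Product: 14 methyl (4aS,8aS)-2,5,5,8a-tetramethyl-7-(trifluoromethanesulfonyloxy)-3,4,4a,5,8,8a-hexahydronaphthalene-1-carboxylate, via lithium enolate 13 (not isolated)
Conditions: Me2CuLi (from MeLi and CuI), Et2O, −20 → 0 °C; PhNTf2, THF, 0 °C → rt
Reagents that add atoms: lithium dimethylcuprate, [Li+].C[Cu-]C; N-phenylbis(trifluoromethanesulfonimide), O=S(=O)(N(c1ccccc1)S(=O)(=O)C(F)(F)F)C(F)(F)F
Why: Cuprate conjugate addition to the β-methyl enone builds the C4 gem-dimethyl carbon (no stereocentre), and O-triflation of the regiodefined enolate turns the helper oxygen at C2 into a leaving group; the tetrasubstituted C9 enoate should not react.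

**Step 8**
Reactants: 14 enol triflate
Product: 15 methyl (4aS,8aS)-2,5,5,8a-tetramethyl-3,4,4a,5,8,8a-hexahydronaphthalene-1-carboxylate
Conditions: Pd(OAc)2 (cat.), PPh3, HCO2H, n-Bu3N, DMF, 60 °C
Reagents that add atoms: none
Why: Palladium-catalysed formate reduction of the enol triflate (oxidative addition, formate decarboxylation, C–H reductive elimination) removes the C2 oxygen and leaves a C2=C3 alkene that is saturated in step 10.

**Step 9**
Reactants: 15 diene ester
Product: 16 [(4aS,8aS)-2,5,5,8a-tetramethyl-3,4,4a,5,8,8a-hexahydronaphthalen-1-yl]methanol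
Conditions: i-Bu2AlH, CH2Cl2, −78 → 0 °C; aq. potassium sodium tartrate
Reagents that add atoms: none
Why: 1,2-Reduction of the hindered conjugated ester by the aluminium hydride gives the allylic alcohol whose hydroxyl group directs step 10.

**Step 10**
Reactants: 16 dienol
Product: 17 [(1S,2S,4aS,8aS)-2,5,5,8a-tetramethyldecahydronaphthalen-1-yl]methanol
Conditions: H2 (1–50 bar), [Ir(cod)(PCy3)(py)]PF6 (cat.), CH2Cl2, rt
Reagents that add atoms: none
Why: Hydroxyl-directed homogeneous hydrogenation with the cationic iridium catalyst should saturate the C2=C3 alkene and the tetrasubstituted C8=C9 alkene; syn delivery of H2 to the α face, opposite the axial C10 methyl, sets C8 (methyl β, 8S) and C9 (CH2OH β).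

**Step 11**
Reactants: 17 alcohol
Product: 18 (1S,2S,4aS,8aS)-2,5,5,8a-tetramethyldecahydronaphthalene-1-carbaldehyde
Conditions: DMP [1,1,1-triacetoxy-1,1-dihydro-1,2-benziodoxol-3(1H)-one], CH2Cl2, rt
Reagents that add atoms: none
Why: Dess–Martin oxidation of the primary alcohol to the aldehyde under non-basic conditions; C8 is not α to the carbonyl and the C9 substituent is already equatorial, so no centre should be scrambled.

**Step 12**
Reactants: 19 2,5-dihydroxybenzaldehyde
Product: 20 2,5-bis(methoxymethoxy)benzaldehyde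
Conditions: MOMCl, i-Pr2NEt, CH2Cl2, 0 °C → reflux
Reagents that add atoms: chloromethyl methyl ether, COCCl
Why: O-Alkylation of both phenols (acetal protection) masks the two para-related oxygens that will later carry the sulfates.

**Step 13**
Reactants: 20 bis-MOM aldehyde
Product: 22 2,5-bis(methoxymethoxy)phenol, via aryl formate 21 (not isolated)
Conditions: mCPBA, CH2Cl2, rt; then K2CO3 (cat.), MeOH, rt
Reagents that add atoms: 3-chloroperoxybenzoic acid, OOC(=O)c1cccc(Cl)c1
Why: Baeyer–Villiger (Dakin-type) oxidation of the electron-rich benzaldehyde with aryl migration, then methanolysis of the formate, exchanges CHO for the third oxygen.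

**Step 14**
Reactants: 22 phenol
Product: 23 1-(benzyloxy)-2,5-bis(methoxymethoxy)benzene
Conditions: BnBr, K2CO3, DMF, rt
Reagents that add atoms: benzyl bromide, BrCc1ccccc1
Why: Williamson ether synthesis puts a benzyl group, orthogonal to the MOM ethers, on the one oxygen that stays unsulfated.

**Step 15**
Reactants: 23 benzyl ether
Product: 24 1-(benzyloxy)-4-bromo-2,5-bis(methoxymethoxy)benzene
Conditions: NBS, MeCN, 0 °C → rt
Reagents that add atoms: N-bromosuccinimide, O=C1CCC(=O)N1Br
Why: Electrophilic aromatic bromination should go para to the benzyloxy group and ortho to a MOM ether, the most activated unhindered position.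

**Step 16**
Reactants: 24 bromoarene; 18 aldehyde
Product: 26 [4-(benzyloxy)-2,5-bis(methoxymethoxy)phenyl][(1S,2S,4aS,8aS)-2,5,5,8a-tetramethyldecahydronaphthalen-1-yl]methanol (C11 epimer mixture), via aryllithium 25 (not isolated)
Conditions: n-BuLi, THF, −78 °C; then 18, −78 → 0 °C
Reagents that add atoms: none
Why: Bromine–lithium exchange and 1,2-addition of the aryllithium to the aldehyde joins the two fragments; the new C11 carbinol centre forms as an epimer mixture and is removed in step 17.

**Step 17**
Reactants: 26 carbinol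
Product: 28 1-(benzyloxy)-2,5-bis(methoxymethoxy)-4-{(E)-[(2S,4aS,8aS)-2,5,5,8a-tetramethyloctahydronaphthalen-1(2H)-ylidene]methyl}benzene, via benzylic mesylate 27 (not isolated)
Conditions: MsCl, Et3N, CH2Cl2, 0 °C → rt
Reagents that add atoms: none
Why: Mesylation of the electron-rich benzylic alcohol and E1-type elimination through the stabilised benzylic cation, which has a β-hydrogen only at C9; the E alkene should result because the aryl group turns away from quaternary C10 toward C8, and the MOM and benzyl ethers survive the basic medium.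

**Step 18**
Reactants: 28 styrene
Product: 30 2-(benzyloxy)-3,6-bis(methoxymethoxy)-5-{(E)-[(2S,4aS,8aS)-2,5,5,8a-tetramethyloctahydronaphthalen-1(2H)-ylidene]methyl}benzaldehyde, via aryllithium 29 (not isolated)
Conditions: n-BuLi, TMEDA, THF, −78 → 0 °C; DMF, −78 °C → rt
Reagents that add atoms: N,N-dimethylformamide, CN(C)C=O
Why: Directed ortho-metalation at C5′, the only position flanked by two ether oxygens (benzyloxy and MOM), then formylation with DMF.

**Step 19**
Reactants: 30 aldehyde
Product: 31 2-(benzyloxy)-3,6-dihydroxy-5-{(E)-[(2S,4aS,8aS)-2,5,5,8a-tetramethyloctahydronaphthalen-1(2H)-ylidene]methyl}benzaldehyde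
Conditions: HCl (dilute), MeOH/THF, rt → 40 °C
Reagents that add atoms: none
Why: Acid-catalysed acetal exchange cleaves both MOM ethers and frees the two para-related phenols, while the benzyl ether is stable; mild acid and short contact are chosen to avoid protonation of the styrene.

**Step 20**
Reactants: 31 hydroquinone
Product: 32 2-(benzyloxy)-3,6-bis(sulfooxy)-5-{(E)-[(2S,4aS,8aS)-2,5,5,8a-tetramethyloctahydronaphthalen-1(2H)-ylidene]methyl}benzaldehyde
Conditions: SO3·pyridine, pyridine, rt → 50 °C
Reagents that add atoms: sulfur trioxide–pyridine complex, [O-]S(=O)(=O)[n+]1ccccc1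
Why: O-Sulfation of the two free phenols with the amine–SO3 complex; the third oxygen is blocked as its benzyl ether, and the aldehyde and alkene do not react.

**Step 21**
Reactants: 32 benzyl ether disulfate
Product: 33 2-hydroxy-3,6-bis(sulfooxy)-5-{(E)-[(2S,4aS,8aS)-2,5,5,8a-tetramethyloctahydronaphthalen-1(2H)-ylidene]methyl}benzaldehyde (target)
Conditions: H2 (1 atm), Pd on carbon, MeOH/EtOAc, rt, short reaction time
Reagents that add atoms: none
Why: Hydrogenolysis of the aryl benzyl ether should be much faster than reduction of the hindered trisubstituted alkene beside quaternary C10; aryl sulfates are stable to these neutral conditions.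

**Compound list**
1 | (R)-(−)-carvone | CC1=CC[C@H](CC1=O)C(C)=C | starting material
2 | lithium dienolate of carvone | [Li+].[O-]C1=C[C@H](C(C)=C)CC=C1C | intermediate
3 | (5R)-2,6-dimethyl-5-(prop-1-en-2-yl)cyclohex-2-en-1-one (C6 epimers, trans drawn) | CC1=CC[C@@H](C(C)=C)[C@H](C)C1=O | intermediate
4 | lithium dienolate of 3 | [Li+].[O-]C1=C(C)[C@H](C(C)=C)CC=C1C | intermediate
5 | methyl 2-[(1S,6S)-1,3-dimethyl-2-oxo-6-(prop-1-en-2-yl)cyclohex-3-en-1-yl]acetate | CC1=CC[C@@H](C(C)=C)[C@](C)(CC(=O)OC)C1=O | intermediate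
6 | lithium enolate from conjugate reduction of 5 | [Li+].[O-]C1=C(C)CC[C@@H](C(C)=C)[C@]1(C)CC(=O)OC | intermediate
7 | methyl 2-[(1S,6S)-1,3-dimethyl-6-(prop-1-en-2-yl)-2-(trifluoromethanesulfonyloxy)cyclohex-2-en-1-yl]acetate | CC1=C(OS(=O)(=O)C(F)(F)F)[C@@](C)(CC(=O)OC)[C@H](C(C)=C)CC1 | intermediate
8 | methyl (5S,6S)-6-(2-methoxy-2-oxoethyl)-2,6-dimethyl-5-(prop-1-en-2-yl)cyclohex-1-ene-1-carboxylate | CC1=C(C(=O)OC)[C@@](C)(CC(=O)OC)[C@H](C(C)=C)CC1 | intermediate
9 | 2-[(1S,6S)-2-(methoxycarbonyl)-1,3-dimethyl-6-(prop-1-en-2-yl)cyclohex-2-en-1-yl]acetic acid | CC1=C(C(=O)OC)[C@@](C)(CC(=O)O)[C@H](C(C)=C)CC1 | intermediate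
10 | acid chloride of 9 | CC1=C(C(=O)OC)[C@@](C)(CC(=O)Cl)[C@H](C(C)=C)CC1 | intermediate
11 | β-chloro ketone (tertiary chloride at C4, either epimer; trans ring fusion as in 12) | CC1=C(C(=O)OC)[C@@]2(C)CC(=O)CC(C)(Cl)[C@@H]2CC1 | intermediate
12 | methyl (4aS,8aS)-2,5,8a-trimethyl-7-oxo-3,4,4a,7,8,8a-hexahydronaphthalene-1-carboxylate | CC1=C(C(=O)OC)[C@@]2(C)CC(=O)C=C(C)[C@@H]2CC1 | intermediate
13 | lithium enolate from cuprate addition to 12 | CC1=C(C(=O)OC)[C@@]2(C)CC([O-])=CC(C)(C)[C@@H]2CC1.[Li+] | intermediate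
14 | methyl (4aS,8aS)-2,5,5,8a-tetramethyl-7-(trifluoromethanesulfonyloxy)-3,4,4a,5,8,8a-hexahydronaphthalene-1-carboxylate | CC1=C(C(=O)OC)[C@@]2(C)CC(OS(=O)(=O)C(F)(F)F)=CC(C)(C)[C@@H]2CC1 | intermediate
15 | methyl (4aS,8aS)-2,5,5,8a-tetramethyl-3,4,4a,5,8,8a-hexahydronaphthalene-1-carboxylate | CC1=C(C(=O)OC)[C@@]2(C)CC=CC(C)(C)[C@@H]2CC1 | intermediate
16 | [(4aS,8aS)-2,5,5,8a-tetramethyl-3,4,4a,5,8,8a-hexahydronaphthalen-1-yl]methanol | CC1=C(CO)[C@@]2(C)CC=CC(C)(C)[C@@H]2CC1 | intermediate
17 | [(1S,2S,4aS,8aS)-2,5,5,8a-tetramethyldecahydronaphthalen-1-yl]methanol | C[C@H]1CC[C@H]2C(C)(C)CCC[C@]2(C)[C@H]1CO | intermediate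
18 | (1S,2S,4aS,8aS)-2,5,5,8a-tetramethyldecahydronaphthalene-1-carbaldehyde | C[C@H]1CC[C@H]2C(C)(C)CCC[C@]2(C)[C@H]1C=O | intermediate
19 | 2,5-dihydroxybenzaldehyde | O=Cc1cc(O)ccc1O | starting material
20 | 2,5-bis(methoxymethoxy)benzaldehyde | COCOc1ccc(OCOC)c(C=O)c1 | intermediate
21 | 2,5-bis(methoxymethoxy)phenyl formate | COCOc1ccc(OCOC)c(OC=O)c1 | intermediate
22 | 2,5-bis(methoxymethoxy)phenol | COCOc1ccc(OCOC)c(O)c1 | intermediate
23 | 1-(benzyloxy)-2,5-bis(methoxymethoxy)benzene | COCOc1ccc(OCOC)c(OCc2ccccc2)c1 | intermediate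
24 | 1-(benzyloxy)-4-bromo-2,5-bis(methoxymethoxy)benzene | COCOc1cc(OCc2ccccc2)c(OCOC)cc1Br | intermediate
25 | [4-(benzyloxy)-2,5-bis(methoxymethoxy)phenyl]lithium | COCOc1cc(OCc2ccccc2)c(OCOC)cc1[Li] | intermediate
26 | [4-(benzyloxy)-2,5-bis(methoxymethoxy)phenyl][(1S,2S,4aS,8aS)-2,5,5,8a-tetramethyldecahydronaphthalen-1-yl]methanol (C11 epimers) | C[C@H]1CC[C@H]2C(C)(C)CCC[C@]2(C)[C@H]1C(O)c1cc(OCOC)c(OCc2ccccc2)cc1OCOC | intermediate
27 | methanesulfonate of 26 | C[C@H]1CC[C@H]2C(C)(C)CCC[C@]2(C)[C@H]1C(OS(C)(=O)=O)c1cc(OCOC)c(OCc2ccccc2)cc1OCOC | intermediate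
28 | 1-(benzyloxy)-2,5-bis(methoxymethoxy)-4-{(E)-[(2S,4aS,8aS)-2,5,5,8a-tetramethyloctahydronaphthalen-1(2H)-ylidene]methyl}benzene | C[C@H]1CC[C@H]2C(C)(C)CCC[C@]2(C)/C1=C/c1cc(OCOC)c(OCc2ccccc2)cc1OCOC | intermediate
29 | C5′-aryllithium of 28 | C[C@H]1CC[C@H]2C(C)(C)CCC[C@]2(C)/C1=C/c1cc(OCOC)c(OCc2ccccc2)c([Li])c1OCOC | intermediate
30 | 2-(benzyloxy)-3,6-bis(methoxymethoxy)-5-{(E)-[(2S,4aS,8aS)-2,5,5,8a-tetramethyloctahydronaphthalen-1(2H)-ylidene]methyl}benzaldehyde | C[C@H]1CC[C@H]2C(C)(C)CCC[C@]2(C)/C1=C/c1cc(OCOC)c(OCc2ccccc2)c(C=O)c1OCOC | intermediate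
31 | 2-(benzyloxy)-3,6-dihydroxy-5-{(E)-[(2S,4aS,8aS)-2,5,5,8a-tetramethyloctahydronaphthalen-1(2H)-ylidene]methyl}benzaldehyde | C[C@H]1CC[C@H]2C(C)(C)CCC[C@]2(C)/C1=C/c1cc(O)c(OCc2ccccc2)c(C=O)c1O | intermediate
32 | 2-(benzyloxy)-3,6-bis(sulfooxy)-5-{(E)-[(2S,4aS,8aS)-2,5,5,8a-tetramethyloctahydronaphthalen-1(2H)-ylidene]methyl}benzaldehyde | C[C@H]1CC[C@H]2C(C)(C)CCC[C@]2(C)/C1=C/c1cc(OS(=O)(=O)O)c(OCc2ccccc2)c(C=O)c1OS(=O)(=O)O | intermediate
33 | 2-hydroxy-3,6-bis(sulfooxy)-5-{(E)-[(2S,4aS,8aS)-2,5,5,8a-tetramethyloctahydronaphthalen-1(2H)-ylidene]methyl}benzaldehyde | C[C@H]1CC[C@H]2C(C)(C)CCC[C@]2(C)/C1=C/c1cc(OS(=O)(=O)O)c(O)c(C=O)c1OS(=O)(=O)O | target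

**Step count**
Total: 21 steps. Longest linear sequence: 17 steps from (R)-carvone (steps 1–11, then 16–21); bromoarene 24 is made in a four-step side branch (steps 12–15).

**Steps most likely to fail**

Step 6. The acylium ion may not be intercepted cleanly by the alkene. Hydrochlorination or protonation of the isopropenyl group, lactonisation of the acid onto the resulting tertiary cation, or proton loss from the C4 cation toward C5 (which would erase the ring-fusion configuration) may compete. The fallback sets out from 8 and comes back at 12, and it closes the same C2–C3 bond by a type 2 carbonyl-ene reaction. One equivalent of i-Bu2AlH in CH2Cl2 at −78 °C should reduce only the unhindered side-chain ester, giving methyl (5S,6S)-2,6-dimethyl-6-(2-oxoethyl)-5-(prop-1-en-2-yl)cyclohex-1-ene-1-carboxylate F1. Me2AlCl in CH2Cl2 at −78 °C should then induce the ene cyclisation of the aldehyde onto the isopropenyl group, giving methyl (4aS,8aS)-7-hydroxy-2,8a-dimethyl-5-methylidene-3,4,4a,5,6,7,8,8a-octahydronaphthalene-1-carboxylate F2. Dess–Martin oxidation should give the β,γ-unsaturated ketone methyl (4aS,8aS)-2,8a-dimethyl-5-methylidene-7-oxo-3,4,4a,5,6,7,8,8a-octahydronaphthalene-1-carboxylate F3, and DBU in CH2Cl2 should move the exocyclic alkene into conjugation to give 12.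

Step 10. The tetrasubstituted C8=C9 alkene beside quaternary C10 may take up hydrogen only sluggishly, and the allylic alcohol may isomerise to the aldehyde or the facial selectivity may erode. The fallback sets out from 15 and comes back at 17; it moves the alkene to a less substituted position before hydrogenation. γ-Deprotonation with LiN(i-Pr)2 and HMPA in THF at −78 °C, then kinetic α-protonation with acetic acid, should give methyl (1S,4aS,8aS)-5,5,8a-trimethyl-2-methylidene-1,2,3,4,4a,5,8,8a-octahydronaphthalene-1-carboxylate F4. Hydrogenation over Pd on carbon should saturate both alkenes, with hydrogen entering C8 from the α face, to give methyl (1S,2S,4aS,8aS)-2,5,5,8a-tetramethyldecahydronaphthalene-1-carboxylate F5. Reduction with LiAlH4 in Et2O should then give 17.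

Step 21. Hydrogenolysis may be accompanied by saturation of the styrenyl alkene or reduction of the aryl aldehyde, and the free aryl sulfates may hydrolyse if the reaction has to be prolonged. The fallback sets out from 31 and comes back at 33; it carries the sulfates as neutral diesters so that the benzyl ether can be cleaved without hydrogen. 2,2,2-Trichloroethyl chlorosulfate with Et3N and DMAP in THF should give 2-(benzyloxy)-5-{(E)-[(2S,4aS,8aS)-2,5,5,8a-tetramethyloctahydronaphthalen-1(2H)-ylidene]methyl}-3,6-bis[(2,2,2-trichloroethoxy)sulfonyloxy]benzaldehyde F6. BCl3 with pentamethylbenzene in CH2Cl2 at −78 °C should cleave the benzyl ether next to the aldehyde to give 2-hydroxy-5-{(E)-[(2S,4aS,8aS)-2,5,5,8a-tetramethyloctahydronaphthalen-1(2H)-ylidene]methyl}-3,6-bis[(2,2,2-trichloroethoxy)sulfonyloxy]benzaldehyde F7. Zn and HCO2NH4 in MeOH should then remove both trichloroethyl groups to give 33.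

**Further compounds**
F1 | step 6 | methyl (5S,6S)-2,6-dimethyl-6-(2-oxoethyl)-5-(prop-1-en-2-yl)cyclohex-1-ene-1-carboxylate | CC1=C(C(=O)OC)[C@@](C)(CC=O)[C@H](C(C)=C)CC1
F2 | step 6 | methyl (4aS,8aS)-7-hydroxy-2,8a-dimethyl-5-methylidene-3,4,4a,5,6,7,8,8a-octahydronaphthalene-1-carboxylate (C7 epimers) | CC1=C(C(=O)OC)[C@@]2(C)CC(O)CC(=C)[C@@H]2CC1
F3 | step 6 | methyl (4aS,8aS)-2,8a-dimethyl-5-methylidene-7-oxo-3,4,4a,5,6,7,8,8a-octahydronaphthalene-1-carboxylate | CC1=C(C(=O)OC)[C@@]2(C)CC(=O)CC(=C)[C@@H]2CC1
F4 | step 10 | methyl (1S,4aS,8aS)-5,5,8a-trimethyl-2-methylidene-1,2,3,4,4a,5,8,8a-octahydronaphthalene-1-carboxylate | C=C1CC[C@H]2C(C)(C)C=CC[C@]2(C)[C@H]1C(=O)OC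
F5 | step 10 | methyl (1S,2S,4aS,8aS)-2,5,5,8a-tetramethyldecahydronaphthalene-1-carboxylate | C[C@H]1CC[C@H]2C(C)(C)CCC[C@]2(C)[C@H]1C(=O)OC
F6 | step 21 | 2-(benzyloxy)-5-{(E)-[(2S,4aS,8aS)-2,5,5,8a-tetramethyloctahydronaphthalen-1(2H)-ylidene]methyl}-3,6-bis[(2,2,2-trichloroethoxy)sulfonyloxy]benzaldehyde | C[C@H]1CC[C@H]2C(C)(C)CCC[C@]2(C)/C1=C/c1cc(OS(=O)(=O)OCC(Cl)(Cl)Cl)c(OCc2ccccc2)c(C=O)c1OS(=O)(=O)OCC(Cl)(Cl)Cl
F7 | step 21 | 2-hydroxy-5-{(E)-[(2S,4aS,8aS)-2,5,5,8a-tetramethyloctahydronaphthalen-1(2H)-ylidene]methyl}-3,6-bis[(2,2,2-trichloroethoxy)sulfonyloxy]benzaldehyde | C[C@H]1CC[C@H]2C(C)(C)CCC[C@]2(C)/C1=C/c1cc(OS(=O)(=O)OCC(Cl)(Cl)Cl)c(O)c(C=O)c1OS(=O)(=O)OCC(Cl)(Cl)Cl
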